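**Retrosynthetic overview**
- The plan rests on the C2=C3 double bond of ring C (the pyranone). C2, bonded to O1 and ring B, is at the ester oxidation level, and C3 is the carbon alpha to the C4 ketone. The bond is therefore cut to an aryl ester carbonyl and an acyl-stabilised phosphorus ylide held ortho to each other on ring A.
- The ylide ester is opened at the O1–acyl bond into 3,4,5-trimethoxybenzoyl chloride (ring B plus C2) and a 2-hydroxyphenacylphosphonium salt (ring A, O1, C4, C3).
- The salt goes back to PPh3 and an alpha-chloro ketone, made by Friedel–Crafts chloroacetylation of twofold-symmetric 1,2,3,5-tetramethoxybenzene with chelation-controlled loss of the one methyl group that uncovers O1. Phosphorus enters by SN2, so no unstabilised ylide meets the aryl ester and electron-rich ring A sees no electrophilic halogen source.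
- Rings A and B are bought. Ring C is the only ring made, and it is closed last, at carbon, under neutral conditions.

Key step: step 4

Remark: the target has no stereocentre and no stereogenic double bond, so its SMILES carries no descriptor. 1,2,3,5-Tetramethoxybenzene is taken as a catalogue compound.

**Step 1**
Reactants: 1 1,2,3,5-tetramethoxybenzene; 2 chloroacetyl chloride
Product: 4 2-chloro-1-(2-hydroxy-3,4,6-trimethoxyphenyl)ethan-1-one, via 2-chloro-1-(2,3,4,6-tetramethoxyphenyl)ethan-1-one 3 (not isolated)
Conditions: AlCl3 (2.2 equiv), CH2Cl2, −10 °C to rt; ice, 2 M HCl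
Reagents that add atoms: none
Why: Friedel–Crafts acylation can only strike one of the two equivalent ring C–H positions of twofold-symmetric 1, and the AlCl3 held on the new ketone oxygen then cleaves by chelation the ortho methoxy group that is buttressed by its 3-methoxy neighbour and twisted out of conjugation (the classical outcome of acylating this arene and pyrogallol trimethyl ether), which frees the oxygen that becomes O1 while the less crowded 6-methoxy group, the later 5-OMe, stays.

**Step 2**
Reactants: 4 2-chloro-1-(2-hydroxy-3,4,6-trimethoxyphenyl)ethan-1-one; 5 triphenylphosphine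
Product: 6 [2-(2-hydroxy-3,4,6-trimethoxyphenyl)-2-oxoethyl]triphenylphosphonium chloride
Conditions: toluene, 90 °C; the salt is filtered off
Reagents that add atoms: none
Why: SN2 quaternisation of PPh3 by a primary alpha-chloro ketone (standard phenacylphosphonium salt formation) runs without base, so the free phenol cannot close to the benzofuran-3-one, and chloride rather than bromide as leaving group keeps halophilic attack and reductive dehalogenation down.

**Step 3**
Reactants: 6 [2-(2-hydroxy-3,4,6-trimethoxyphenyl)-2-oxoethyl]triphenylphosphonium chloride; 7 3,4,5-trimethoxybenzoyl chloride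
Product: 9 3,5,6-trimethoxy-2-[(triphenylphosphoranylidene)acetyl]phenyl 3,4,5-trimethoxybenzoate, via 2-hydroxy-3,4,6-trimethoxyphenacylidenetriphenylphosphorane 8 (not isolated)
Conditions: Et3N (2.3 equiv), then 7 (1.0 equiv), DMAP (5 mol %), CH2Cl2, 0 °C to rt; cold aq NaHCO3 wash, concentration below 30 °C
Reagents that add atoms: none
Why: The first equivalent of Et3N takes the acidic P–CH2–C=O proton to give the keto-stabilised ylide 8, and DMAP-catalysed esterification then goes to the aryl oxide oxygen, a far better acyl acceptor than the doubly delocalised ylide carbon, any aroyl group caught first on the enolate oxygen being handed on to the adjacent phenol oxygen through a six-membered transition state (O-acylation of 2-hydroxyphenacylidene phosphoranes with acid chlorides and an amine base is known chemistry).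

**Step 4**
Reactants: 9 3,5,6-trimethoxy-2-[(triphenylphosphoranylidene)acetyl]phenyl 3,4,5-trimethoxybenzoate
Product: 11 bannamurpanisin [5,7,8-trimethoxy-2-(3,4,5-trimethoxyphenyl)-4H-chromen-4-one], via cis-fused oxaphosphetane 10 (not isolated)
Conditions: dry toluene (0.02 M), reflux, N2
Reagents that add atoms: none
Why: The ylide carbon of 9 (the later C3) adds to the carbonyl carbon of the ortho aroyloxy group (the later C2), the alkoxide so formed bonds to the phosphonium centre to give the cis-fused oxaphosphetane 10, and cycloreversion ejects Ph3P=O and leaves the C2=C3 double bond. The closest known reaction type is this very one, the intramolecular Wittig olefination of an ester carbonyl in 2-acyloxyphenacylidene phosphoranes, an established way to chromones and flavones, with the benzofuran synthesis from 2-acyloxybenzylphosphonium salts as its lower homologue. Ring C closes in the 6-exo-trig mode, since the attacked C=O bond lies outside the six-membered ring C3–C4–C4a–C8a–O1–C2, whose O1–C2 bond is already in place as the ester link. No stereocentre results, because the two sp3 carbons of 10 return to sp2 when the four-membered ring breaks up. The step needs olefination to win over O-to-C aroyl migration (loss of the aryl oxide from the same adduct), over acyl transfer between molecules and over hydrolysis: the electron-rich aryl oxide is a reluctant leaving group, phosphorus sits within bonding distance of the new alkoxide, a migrated aroyl group can return to the same adduct by re-addition of the phenol oxygen whereas loss of Ph3P=O to the aromatic pyranone is irreversible, and dilution with exclusion of water deals with the other two. An acyl-stabilised ylide would leave an ordinary alkyl ester alone, but here the partner is an activated phenyl-type ester fixed in the ortho position, and the neutral medium spares all six methyl ethers.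

**Compound list**
1 | 1,2,3,5-tetramethoxybenzene | COc1cc(OC)c(OC)c(OC)c1 | starting material
2 | chloroacetyl chloride | O=C(Cl)CCl | starting material
3 | 2-chloro-1-(2,3,4,6-tetramethoxyphenyl)ethan-1-one (formed in the flask, not isolated) | COc1cc(OC)c(C(=O)CCl)c(OC)c1OC | intermediate
4 | 2-chloro-1-(2-hydroxy-3,4,6-trimethoxyphenyl)ethan-1-one | COc1cc(OC)c(C(=O)CCl)c(O)c1OC | intermediate
5 | triphenylphosphine | c1ccc(cc1)P(c1ccccc1)c1ccccc1 | starting material
6 | [2-(2-hydroxy-3,4,6-trimethoxyphenyl)-2-oxoethyl]triphenylphosphonium chloride | COc1cc(OC)c(C(=O)C[P+](c2ccccc2)(c2ccccc2)c2ccccc2)c(O)c1OC.[Cl-] | intermediate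
7 | 3,4,5-trimethoxybenzoyl chloride | COc1cc(C(Cl)=O)cc(OC)c1OC | starting material
8 | 2-hydroxy-3,4,6-trimethoxyphenacylidenetriphenylphosphorane, i.e. 1-(2-hydroxy-3,4,6-trimethoxyphenyl)-2-(triphenylphosphoranylidene)ethan-1-one (formed in the flask, not isolated) | COc1cc(OC)c(C(=O)C=P(c2ccccc2)(c2ccccc2)c2ccccc2)c(O)c1OC | intermediate
9 | 3,5,6-trimethoxy-2-[(triphenylphosphoranylidene)acetyl]phenyl 3,4,5-trimethoxybenzoate (key-step precursor) | COc1cc(OC)c(C(=O)C=P(c2ccccc2)(c2ccccc2)c2ccccc2)c(OC(=O)c2cc(OC)c(OC)c(OC)c2)c1OC | intermediate
10 | oxaphosphetane across C2–C3 of the nascent ring C (P on C3, O on C2, H-3 and ring B cis; racemic, relative configuration drawn; not isolated) | O=C1[C@H]2[C@](Oc3c1c(OC)cc(OC)c3OC)(c1cc(OC)c(OC)c(OC)c1)OP2(c1ccccc1)(c1ccccc1)c1ccccc1 | intermediate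
11 | bannamurpanisin, 5,7,8-trimethoxy-2-(3,4,5-trimethoxyphenyl)-4H-chromen-4-one | COc1cc(-c2cc(=O)c3c(OC)cc(OC)c(OC)c3o2)cc(OC)c1OC | target

Total step count: 4
Longest linear sequence: 4 steps (1 → 4 → 6 → 9 → 11)

**Steps most likely to fail**

**Step 4.** O-to-C aroyl migration may outrun P–O bond formation in the adduct. Alternatively, the hindered and strongly delocalised ylide may fail to add to the ester carbonyl at reflux. The fallback sets out from 6 and comes back at 11, and it closes ring C at oxygen instead of at carbon.
- Salt 6 is freed with Et3N to ylide 8.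
- Ylide 8 is heated in toluene with bought 3,4,5-trimethoxybenzaldehyde. This is an intermolecular Wittig olefination of an aldehyde, E-selective for a stabilised ylide, and it should give (E)-1-(2-hydroxy-3,4,6-trimethoxyphenyl)-3-(3,4,5-trimethoxyphenyl)prop-2-en-1-one F1.
- Catalytic I2 in DMSO at 120–130 °C, the standard oxidative cyclisation of 2'-hydroxychalcones, then forms O1–C2 by oxa-Michael addition and dehydrogenates the flavanone stage to 11.

**Step 1.** Ether cleavage may occur at the less crowded 6-methoxy group or at more than one methoxy group, and the chloroacetyl side chain may erode under the Lewis acid. The site of cleavage is to be checked on 4 by NOE, since H-5 should lie next to two methoxy groups. The fallback sets out from 7 and from bought 2,4,5-trimethoxybenzoic acid (COc1cc(OC)c(C(=O)O)cc1OC) and comes back at 9. It bypasses steps 1 to 3 and installs the phenol oxygen instead of unmasking it.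
- The acid is lithiated twice with s-BuLi and TMEDA in THF at −78 °C. This is a directed ortho-metalation in which the carboxylate and the 5-methoxy group converge on the only C–H ortho to the carboxylate.
- The aryllithium is trapped with B(OMe)3 and oxidised with H2O2 to 2-hydroxy-3,4,6-trimethoxybenzoic acid F2.
- O-Aroylation with 7 in pyridine and CH2Cl2 at 0 °C, where aqueous work-up cleaves any mixed anhydride, gives 3,4,6-trimethoxy-2-[(3,4,5-trimethoxybenzoyl)oxy]benzoic acid F3.
- (COCl)2 with catalytic DMF gives 3,4,6-trimethoxy-2-[(3,4,5-trimethoxybenzoyl)oxy]benzoyl chloride F4.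
- Exactly two equivalents of methylenetriphenylphosphorane (from methyltriphenylphosphonium bromide and NaHMDS) are run slowly into F4 at −78 °C. The ylide is then never in excess over the acid chloride, which is far more electrophilic than the aryl ester. The first equivalent is C-acylated and the second acts as base (transylidation) to give 9.

**Step 3.** Aroylation may take place at the ylide carbon, or may stay on its enolate oxygen, instead of reaching the hindered, hydrogen-bonded phenol oxygen. The fallback sets out from 4 and 7 and comes back at 9. It puts the ester in place before phosphorus, so that no ylide is present when the acyl chloride is.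
- i-Pr2NEt is added last and slowly to 4, 7 and catalytic DMAP in CH2Cl2 at −20 °C. The phenoxide then meets the acyl chloride before it can displace its own chloride, and the product should be 2-(chloroacetyl)-3,5,6-trimethoxyphenyl 3,4,5-trimethoxybenzoate F5.
- PPh3 in toluene at 80 °C quaternises F5 to (2-oxo-2-{3,4,6-trimethoxy-2-[(3,4,5-trimethoxybenzoyl)oxy]phenyl}ethyl)triphenylphosphonium chloride F6.
- One equivalent of Et3N in CH2Cl2 at 0 °C followed by a water wash deprotonates F6 to 9.

**Further compounds**
F1 | step 4 | (E)-1-(2-hydroxy-3,4,6-trimethoxyphenyl)-3-(3,4,5-trimethoxyphenyl)prop-2-en-1-one | COc1cc(OC)c(C(=O)/C=C/c2cc(OC)c(OC)c(OC)c2)c(O)c1OC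
F2 | step 1 | 2-hydroxy-3,4,6-trimethoxybenzoic acid | COc1cc(OC)c(C(=O)O)c(O)c1OC
F3 | step 1 | 3,4,6-trimethoxy-2-[(3,4,5-trimethoxybenzoyl)oxy]benzoic acid | COc1cc(OC)c(C(=O)O)c(OC(=O)c2cc(OC)c(OC)c(OC)c2)c1OC
F4 | step 1 | 3,4,6-trimethoxy-2-[(3,4,5-trimethoxybenzoyl)oxy]benzoyl chloride | COc1cc(OC)c(C(Cl)=O)c(OC(=O)c2cc(OC)c(OC)c(OC)c2)c1OC
F5 | step 3 | 2-(chloroacetyl)-3,5,6-trimethoxyphenyl 3,4,5-trimethoxybenzoate | COc1cc(OC)c(C(=O)CCl)c(OC(=O)c2cc(OC)c(OC)c(OC)c2)c1OC
F6 | step 3 | (2-oxo-2-{3,4,6-trimethoxy-2-[(3,4,5-trimethoxybenzoyl)oxy]phenyl}ethyl)triphenylphosphonium chloride | COc1cc(OC)c(C(=O)C[P+](c2ccccc2)(c2ccccc2)c2ccccc2)c(OC(=O)c2cc(OC)c(OC)c(OC)c2)c1OC.[Cl-]
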